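(Readings and results are simulated with constants of no real substance.)

The target in the alder run reached 49.0 % at 2.50 min and was flattening there, so I asked what could still be taken from that level in the new flasks.

| flask | starting material | protic impurity | catalyst | temperature | remark | time |
|---|---|---|---|---|---|---|
| birch | 0.050 M | 5 mM | 1 mM | 20 °C | run made earlier |  |
| oak | 0.075 M | 5 mM | 1 mM | 31 °C | run made earlier |  |
| alder | 0.10 M | 5 mM | 2 mM | 20 °C | run made earlier |  |
| Thursday's | 0.10 M | 5.00 mM | 1.0 mM | 15 °C |  | 4.0 min |
| Wednesday's | 0.10 M | 5.00 mM | 1.0 mM |  | at 35 °C until 3.0 min, from then on at 15 °C | 4.0 min |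
| Sunday's | 0.10 M | 5.00 mM | 1.0 mM | 35 °C |  | 4.0 min |

birch run (percent of the starting material charged)

| time / min | target / % |
|---|---|
| 0.500 | 14.6 |
| 1.00 | 27.0 |
| 1.33 | 31.5 |
| 2.00 | 40.2 |
| 2.50 | 42.1 |

oak run (percent of the starting material charged)

| time / s | target / % |
|---|---|
| 15.0 | 12.7 |
| 25.0 | 21.4 |
| 40.0 | 30.6 |
| 50.0 | 33.6 |
| 60.0 | 37.3 |

alder run (percent of the starting material charged)

| time / min | target / % |
|---|---|
| 0.200 | 13.0 |
| 0.667 | 31.4 |
| 1.00 | 42.3 |
| 1.50 | 45.8 |
| 2.50 | 49.0 |

(readings scatter by 1 percentage point)

- the analysis behind the earlier runs scatters by 1 percentage point, standard deviation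

- which flask leads in amount of target, in percent of the starting material charged ("all alike" within 1.5 percentage points) (Thursday's / Wednesday's / Sunday's / all alike)
- how much target is there at the end, in percent of the starting material charged: Thursday's
- how much target is there at the end, in percent of the starting material charged: Wednesday's
- how much target is there at the end, in percent of the starting material charged: Sunday's

I wrote the balance of the protic impurity, the limiting reagent of the quench, assuming that one molecule of it spoils one of starting material. Its charge divided by that of the starting material, 5.00 %, I called the quench ceiling: the share of the charge the impurity can take, and the ceiling times the part of the impurity consumed gives the share taken so far.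

Alder has the same ceiling, and target held 49.0 % of its charge. At that reading I reckoned the full ceiling as worth about 2.4 percentage points of target, and I assumed that Sunday's and Wednesday's, the two flasks started at 35 °C, lose the full ceiling and stand near 46.5 %.

One number was not enough. The new flasks share it, so by itself it does not rank them, and that cost is larger than the margin of 1.5 points. Thursday's needed a second look: it gets 0.800 of the catalyst-time alder had at its last reading, and at 15 °C against 20 °C. I put it a little below that level and called the contest a tie within the margin.

The forecast gave 45 % for Thursday's, 48.5 % for Wednesday's and 48 % for Sunday's, with Wednesday's ahead, though it said of Wednesday's “lead over Sunday is uncertain”, and so it differed from my tie.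

The flasks gave 45.2 % for Thursday's, 45.6 % for Wednesday's and 45.9 % for Sunday's: all alike.

    starting material + catalyst ⇌ target + catalyst, rate k1*[starting material]*[catalyst] forward; the back reaction follows from the equilibrium constant (K = 1.30, k = 13.2 /M/s, Ea = 35.0 kJ/mol, ΔH = 6.00 kJ/mol)
    target + catalyst ⇌ isomer of the product + catalyst, rate k2*[catalyst]*[target] forward; the back reaction follows from the equilibrium constant (K = 0.735, k = 0.391 /M/s, Ea = 36.0 kJ/mol, ΔH = −3.00 kJ/mol)
    isomer of the product + catalyst ⇌ starting material + catalyst, rate k3*[catalyst]*[isomer of the product] forward; the back reaction follows from the equilibrium constant (k = 0.365 /M/s, Ea = 67.0 kJ/mol)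
    starting material + protic impurity → quenched substrate (k = 0.0918 /M/s, Ea = 46.0 kJ/mol)
    starting material → uncatalysed product (k = 8.55 × 10⁻⁴ /s, Ea = 83.0 kJ/mol)
    (constants at 35 °C)

Sunday's had kept 35 % of its own charge of impurity at 4.00 min, so the ceiling gives 3.25 % spoiled, and quenched substrate stood at 3.23 %. Uncatalysed product in Sunday's, at 9.70 %, stood above the ceiling. In Sunday's read at 15 min, 6.5 % of the charged impurity remained, the ceiling gives 4.68 %, and quenched substrate stood at 4.67 %.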